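What is left of the starting material is the clock we shall read, so we start from that fraction of the charge.

| flask | starting material | partner | protic impurity | remark | time |
|---|---|---|---|---|---|
| dawn | 0.10 M | 0.40 M | 0.010 M | run made earlier |  |
| spring | 0.050 M | 0.40 M | 0.010 M | run made earlier |  |
| summer | 0.075 M | 0.40 M | 0.010 M | run made earlier |  |
| gamma | 0.10 M (in portions, 4, over 80 min) | 0.400 M | 0.0100 M | first portion at the start, last at 80 min | 1.5 h |
| eta | 0.10 M | 0.400 M (fed, over 80 min) | 0.0100 M | all else is in the flask from the start; the feed brings no volume worth counting | 1.5 h |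
| alpha | 0.10 M (fed, over 80 min) | 0.400 M | 0.0100 M | all else is in the flask from the start; the feed brings no volume worth counting | 1.5 h |
| zeta | 0.10 M | 0.400 M | 0.0100 M | everything together at the start | 1.5 h |

| run | time / min | target / % | starting material / % |
|---|---|---|---|
| dawn | 4.00 | 4.4 | 96.8 |
| dawn | 6.00 | 5.1 | 94.0 |
| dawn | 10.0 | 7.6 | 91.6 |
| dawn | 15.0 | 11.5 | 87.6 |
| dawn | 25.0 | 15.6 | 81.6 |
| dawn | 40.0 | 20.6 | 72.9 |
| dawn | 50.0 | 22.5 | 68.8 |
| spring | 8.00 | 6.4 | 93.3 |
| spring | 12.0 | 9.7 | 89.5 |
| spring | 15.0 | 11.3 | 86.9 |
| spring | 25.0 | 15.4 | 80.9 |
| spring | 40.0 | 20.3 | 72.2 |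
| spring | 60.0 | 25.5 | 63.7 |
| spring | 90.0 | 29.2 | 54.2 |
| summer | 5.00 | 4.7 | 95.2 |
| summer | 15.0 | 10.6 | 86.8 |
| summer | 25.0 | 14.4 | 80.8 |
| summer | 40.0 | 20.0 | 72.0 |
| summer | 50.0 | 22.9 | 68.4 |
| summer | 80.0 | 27.8 | 58.6 |
| summer | 90.0 | 29.1 | 54.8 |

(scatter of a reading: 0.5 percentage points)

- the flask with the highest amount of target, in percent of the starting material charged ("all alike" if they lie within 1.5 percentage points) (gamma / eta / alpha / zeta / all alike)
- final target, as a percentage of the starting material charged, in gamma
- final target, as a percentage of the starting material charged, in eta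
- final target, as a percentage of the starting material charged, in alpha
- final target, as a percentage of the starting material charged, in zeta

- steps that have been proposed: partner + protic impurity -> quenched reagent; starting material + partner -> target; target <-> isomer of the product; 2 partner -> side product

Which numbers must we know well? The charge of starting material hardly: at 90.0 min target reads 29.2% from 0.050 M and 29.1% from 0.075 M, with a scatter of 0.5 percentage points. The loss looks first order in starting material, so the fractions carry over from one charge to another and we read zeta from these runs: 54.5% left and 29.1% target. The protic impurity can take 2.50% of the partner, and every flask has the same amount, so this small correction already sits in the readings.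

The slowing of the reaction matters more. Call exposure the logarithm of charge over what is left. If partner goes mainly by pairing with itself, exposure grows as C times the logarithm of one plus t over T. With T at 90.0 min, this gives an exposure ratio between 90.0 min and 40.0 min of 1.88, and the readings give 1.88. So C, the exposure scale, is 0.876.

A portion added at time s keeps the curve's final fraction divided by its fraction at s. Gamma's portions then keep 75.0% on average, while a clock that never slowed gives 72.8%. Target per unit lost reads 0.721 at 50.0 min and 0.641 at 90.0 min. Taking the middle, we reckon gamma's target at 17.0%.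

The forecast gives gamma 17.5%, eta 22.5%, alpha 17.5%, zeta 29.2%, and names zeta, holding that late addition “exposes it to decayed partner”. Its gamma stands a little above ours.

The flasks give gamma 17.4%, eta 23.0%, alpha 17.6% and zeta 29.0%, so zeta leads.

    partner + protic impurity → quenched reagent (k = 0.0101 L mol⁻¹ s⁻¹)
    starting material + partner → target (k = 4.11 × 10⁻⁴ L mol⁻¹ s⁻¹)
    target ⇌ isomer of the product (K = 0.660, k = 3.73 × 10⁻⁴ s⁻¹)
    2 partner → side product (k = 2.02 × 10⁻⁴ L mol⁻¹ s⁻¹)

Gamma holds 75% of its starting material at the end, against our 75.0%. We now use C on the neighbour of zeta with 1.0 M of partner. We shorten T in the ratio of the partner charges and keep C, which gives 33.4% left at 1.50 h. That flask holds 32.6% of its starting material then, with target at 43.0%.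

The runs were generated by integration with constants of no real substance; the scatter is artificial.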